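A kineticist and a bookkeeper dispute two flasks charged alike, one of them warmer, with the blue run before them.

in all of them: free monomer 10 mM; initiator 7.6 mol%; impurity 0.55 mM
- blue: transfer agent 0.50 mM; temperature 20 °C; run made earlier
- Sunday's: transfer agent 1.00 mM; temperature 20 °C; time 2.5 min
- Thursday's: transfer agent 1.00 mM; temperature 45 °C; time 2.5 min

- blue (time / s: monomer in chains / %, free monomer / %): 10.0: 33.6, 66.9; 20.0: 55.5, 41.8; 30.0: 69.0, 28.6

(readings scatter by 0.5 percentage points)

- the earlier runs do not show what temperature does; that part of a forecast is a guess
- no earlier run changes the charge of transfer agent; that part of a forecast is a guess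

* the flask with the highest amount of monomer in chains, in percent of the free monomer charged ("all alike" if they lie within 1.5 percentage points) (Sunday's / Thursday's / all alike)
* final monomer in chains, as a percentage of the free monomer charged, in Sunday's
* final monomer in chains, as a percentage of the free monomer charged, in Thursday's

The kineticist reads the blue run as a single first-order decay of free monomer, the pseudo-first-order view. The last reading gives him a constant of 0.0417 s⁻¹, which over 2.5 min leaves 0.192% free monomer. He books whatever has reacted as monomer in chains, so for him the answer is simply the conversion.

The bookkeeper adds the two columns instead. At 10.0 s the shortfall from the charge is −0.5 percentage points, at 20.0 s it is 2.7 points, and at 30.0 s it is 2.4 points, against a scatter of 0.5 points per reading. Suppose whatever vanishes needs monomer that has already reacted. The gap then starts from nothing and climbs with the square of the converted fraction, as long as the uptake per free monomer holds steady. Dividing each of the later two gaps by that square and averaging gives 6.34%. She calls this ratio, the gap a flask reaches at full conversion, the leak, a kind of selectivity factor, and it is a rough reading. So she expects a ceiling of 93.7%, not the conversion.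

She grants him low conversion: at 10.0 s the leak predicts a gap of 0.69 points, against a scatter of 0.5 points per reading, and there his view serves.

My own reckoning follows hers: both flasks convert nearly all of their free monomer and end near or under 93.7%, alike, with the effects of more transfer agent and of warmth being guesses that I lean downward.

The forecast, on the kineticist's side though lower than his arithmetic and above my ceiling, gave 97% for Sunday's, 97% for Thursday's, and all alike: “Both flasks should finish high and alike.”

The simulation gives 89.7% in Sunday's and 89.3% in Thursday's, so all alike.

    free monomer + initiator → living end + monomer in chains (k = 30.8 L mol⁻¹ s⁻¹, Ea = 50.0 kJ mol⁻¹)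
    free monomer + living end → monomer in chains + living end, rate k2*[living end]*[free monomer] (k = 98.9 L mol⁻¹ s⁻¹, Ea = 35.0 kJ mol⁻¹)
    living end + transfer agent → dead chain (kL = 14.2 L mol⁻¹ s⁻¹, Ea = 42.0 kJ mol⁻¹)
    free monomer + monomer in chains → side product (k = 0.262 L mol⁻¹ s⁻¹, Ea = 37.0 kJ mol⁻¹)
    initiator + impurity → spent initiator (k = 423 L mol⁻¹ s⁻¹, Ea = 42.0 kJ mol⁻¹)
    (constants at 20 °C)

Thursday's ends with 10.1% side product, counted as two in every percentage, and 0.588% free monomer, a leak of 10.3%, higher than the blue reading. With the step to side product taken away, Thursday's ends at 98.2% instead of 89.3%, so that step is the main reason for the shortfall. The neighbour of Thursday's charged with 2.5 mM transfer agent ends with 31.3% side product and 12% free monomer, a leak of 40.4%.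

The data were computed for an exercise; scatter was added.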